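## Retrosynthetic overview
- Target 12 is an 8,8''-biapigenin with a single 7-OMe, and it has no stereocenters. I assume the hindered C8–C8'' biaryl axis is not configurationally stable (free rotation), so there is no enantiomer to set.
- The one key disconnection is the C8–C8'' biaryl bond, made by Suzuki–Miyaura coupling of an 8-iodoflavone (the 7-OMe half) with an 8-pinacolboronate (the 7-OH half, carried as 7-OBn).
- Both chromone rings are already present in commercial genkwanin and apigenin, so no rings are formed. The order is: protect 4'-OH (and 7-OH on the apigenin half), install C8 iodide, convert one iodide to Bpin, couple, then remove all benzyl groups.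
- The chelated 5-OH is left unprotected throughout, which saves steps.
- Assumption: genkwanin (apigenin 7-methyl ether) is purchased.

## Route

**Step 1**
Reactants: 1 genkwanin; 2 benzyl bromide
Product: 3 4'-O-benzylgenkwanin
Conditions: BnBr (1.1 equiv), K2CO3, DMF, rt
Reagents that add atoms: BnBr, BrCc1ccccc1
Why: Under mild base only the 4'-OH is a free, non-chelated phenol (7-OH is already OMe, 5-OH is H-bonded to C4=O), so Williamson O-benzylation is selective.

**Step 2**
Reactants: 3 4'-O-benzylgenkwanin; 4 N-iodosuccinimide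
Product: 5 8-iodo-4'-O-benzylgenkwanin
Conditions: NIS, cat. TFA, MeCN, rt
Reagents that add atoms: NIS, O=C1CCC(=O)N1I
Why: Electrophilic aromatic iodination (SEAr) goes onto the electron-rich A ring. C8 is para to 5-OH and ortho to both 7-OMe and the ring oxygen, while the 4'-OBn ring is far less nucleophilic. I assume C8 is favored over C6.

**Step 3**
Reactants: 6 apigenin; 2 benzyl bromide
Product: 7 4',7-di-O-benzylapigenin
Conditions: BnBr (2.2 equiv), K2CO3, DMF, 60 °C
Reagents that add atoms: BnBr, BrCc1ccccc1
Why: The 7-OH and 4'-OH are the acidic, non-chelated phenols and are benzylated (Williamson), while the chelated 5-OH stays free.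

**Step 4**
Reactants: 7 4',7-di-O-benzylapigenin; 4 NIS
Product: 8 8-iodo-4',7-di-O-benzylapigenin
Conditions: NIS, cat. TFA, MeCN, rt
Reagents that add atoms: NIS, O=C1CCC(=O)N1I
Why: Same SEAr as Step 2. C8 is the only remaining position para to 5-OH and flanked by two oxygens, and C6 is the minor site.

**Step 5**
Reactants: 8 8-iodo-4',7-di-O-benzylapigenin; 9 bis(pinacolato)diboron
Product: 10 4',7-di-O-benzylapigenin-8-Bpin
Conditions: B2pin2 (1.5 equiv), Pd(dppf)Cl2 (5 mol%), KOAc, dioxane, 80 °C
Reagents that add atoms: B2pin2, CC1(C)OB(OC1(C)C)B1OC(C)(C)C(C)(C)O1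
Why: Miyaura borylation converts the aryl iodide to the aryl Bpin. The benzyl ethers, the chromone and the chelated 5-OH are untouched by the mild KOAc base.

**Step 6**
Reactants: 5 8-iodo-4'-O-benzylgenkwanin; 10 4',7-di-O-benzylapigenin-8-Bpin
Product: 11 tri-O-benzyl cupressuflavone 7-methyl ether
Conditions: Pd2(dba)3, SPhos, K3PO4, toluene/H2O (10:1), 100 °C
Reagents that add atoms: none
Why: Suzuki–Miyaura cross-coupling forms the C8–C8'' bond. A bulky, electron-rich biaryl phosphine (SPhos) is known to couple 2,6-dioxygenated aryl partners, and using two different halves fixes the 7-OMe/7''-O-protecting-group asymmetry without a statistical step. There are no stereocenters.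

**Step 7**
Reactants: 11 tri-O-benzyl cupressuflavone 7-methyl ether
Product: 12 cupressuflavone 7-methyl ether (target)
Conditions: H2 (1 atm), 10% Pd/C, THF/MeOH, rt
Reagents that add atoms: none (H2 only adds hydrogen)
Why: Hydrogenolysis cleaves the three aryl benzyl ethers (4', 4'' and 7'') to give the free phenols. The 7-OMe, the flavone C2=C3 and the C4=O survive these mild conditions, and the 5-OH groups were never protected.

## Compound list
1 | genkwanin (apigenin 7-methyl ether) | COc1cc(O)c2c(=O)cc(-c3ccc(O)cc3)oc2c1 | starting material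
2 | benzyl bromide | BrCc1ccccc1 | starting material
3 | 4'-O-benzylgenkwanin | COc1cc(O)c2c(=O)cc(-c3ccc(OCc4ccccc4)cc3)oc2c1 | intermediate
4 | N-iodosuccinimide | O=C1CCC(=O)N1I | starting material
5 | 8-iodo-4'-O-benzylgenkwanin | COc1cc(O)c2c(=O)cc(-c3ccc(OCc4ccccc4)cc3)oc2c1I | intermediate
6 | apigenin | O=c1cc(-c2ccc(O)cc2)oc2cc(O)cc(O)c12 | starting material
7 | 4',7-di-O-benzylapigenin | O=c1cc(-c2ccc(OCc3ccccc3)cc2)oc2cc(OCc3ccccc3)cc(O)c12 | intermediate
8 | 8-iodo-4',7-di-O-benzylapigenin | O=c1cc(-c2ccc(OCc3ccccc3)cc2)oc2c(I)c(OCc3ccccc3)cc(O)c12 | intermediate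
9 | bis(pinacolato)diboron | CC1(C)OB(OC1(C)C)B1OC(C)(C)C(C)(C)O1 | starting material
10 | 4',7-di-O-benzylapigenin-8-Bpin | O=c1cc(-c2ccc(OCc3ccccc3)cc2)oc2c(B3OC(C)(C)C(C)(C)O3)c(OCc3ccccc3)cc(O)c12 | intermediate
11 | tri-O-benzyl cupressuflavone 7-methyl ether | COc1cc(O)c2c(=O)cc(-c3ccc(OCc4ccccc4)cc3)oc2c1-c1c(OCc2ccccc2)cc(O)c2c(=O)cc(-c3ccc(OCc4ccccc4)cc3)oc12 | intermediate
12 | cupressuflavone 7-methyl ether (achiral, no stereocenters) | COc1cc(O)c2c(=O)cc(-c3ccc(O)cc3)oc2c1-c1c(O)cc(O)c2c(=O)cc(-c3ccc(O)cc3)oc12 | target

## Totals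
Total steps: 7. Longest linear sequence: 5 steps (apigenin → 7 → 8 → 10 → 11 → 12).

## Three steps most likely to fail
1. **Step 6 (hindered Suzuki coupling).** The biaryl is tetra-ortho-substituted, and the 2,6-dioxygenated Bpin is prone to protodeboronation.
   - Fallback: skip the boronate and do a Cu-mediated Ullmann cross-coupling of iodides 5 and 8 (Cu bronze, DMF, 140–150 °C, one partner in excess). Then separate heterodimer 11 from the two homodimers.
2. **Step 5 (borylation of the hindered iodide).** Hydrodeiodination or protodeboronation can compete.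
   - Fallback: change the organometallic partner. Make the 8-SnMe3 flavone with Me3SnSnMe3 and Pd(PPh3)4, then run a Stille coupling with 5 (Pd, CuI, CsF).
3. **Step 4 (and Step 2, same reaction): C8 versus C6 iodination regioselectivity.**
   - Fallback: change the order of events. Iodinate the 7-OH-free, 4'-OBn flavone, where the phenoxide directs to C8, and then alkylate the 7-OH. Use MeI for the 7-OMe half and BnBr for the 7-OBn half.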